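**Retrosynthetic overview**

1. Target ⇐ its 1,3-bis-silyl ether ⇐ open-chain (Z)-enal carrying a 2-(methoxycarbonyl)allylboronate: the C6–C7 bond is closed by an intramolecular allylboration catalysed by a chiral phosphoric acid. The ten-membered carbocycle forms first and the cis-fused α-methylene γ-lactone closes directly afterwards in the same flask (the only ring-forming step).
2. Open-chain precursor ⇐ allylic bromide (Br→Bpin exchange, C8 angeloylation, C6 unmasking) ⇐ 2-substituted allylsilane (C1–C6, C9, C10, C14, C15) + bromo enal (C7, C8, C11–C13) by a catalytic asymmetric Hosomi–Sakurai reaction (C8–C9 bond, C8 stereocentre).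
3. Allylsilane ⇐ β-silyloxy aldehyde + (Z)-3-iodobut-2-en-1-ol by asymmetric Nozaki–Hiyama–Kishi coupling (C3–C4 bond, C3 stereocentre; the Z-alkene is carried in from the iodide).
4. β-Silyloxy aldehyde ⇐ 2-(silylmethyl)acrolein + acetaldehyde silyl enol ether by an organocatalytic Mukaiyama aldol reaction (first stereocentre, C1); the acrolein comes from 2-bromoallylsilane and DMF.
5. Bromo enal ⇐ Morita–Baylis–Hillman adduct of 2,2-dimethoxyacetaldehyde and methyl acrylate; the iodide ⇐ but-2-yn-1-ol.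

Assumption: the SMILES is read literally as the (1S,3S,6S,7R,8R)-4Z isomer (germacrane numbering, used for atom labels throughout) with a cis-fused 12,6-lactone and a (Z)-angelate at C8; where the facial sense of a chiral catalyst on these exact substrates is not documented, the enantiomer or face named is the one expected by analogy and the antipode would be used otherwise.

**Route**

Step 1
Reactants: 1 but-2-yn-1-ol
Product: 3 (2Z)-3-iodobut-2-en-1-ol, via alkenylalanate 2 (not isolated)
Conditions: NaAlH2(OCH2CH2OCH3)2, THF, 0 °C to rt; then I2, THF, −78 °C to 0 °C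
Reagents that add atoms: iodine ([I][I]); NaAlH2(OCH2CH2OCH3)2 ([Na+].[AlH2-](OCCOC)OCCOC)
Why: Hydroxyl-directed trans-hydroalumination of the propargylic alcohol puts aluminium on the distal carbon cis to the CH2O group (the sodium, aluminium and alkoxy groups of the hydride reagent are found in intermediate 2 only), and iodinolysis with retention gives the (Z)-vinyl iodide that fixes the later C4=C5 geometry (alkyne hydroalumination–iodination).

Step 2
Reactants: 4 (2-bromoprop-2-en-1-yl)trimethylsilane; 5 N,N-dimethylformamide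
Product: 7 2-[(trimethylsilyl)methyl]prop-2-enal, via vinyllithium 6 (not isolated)
Conditions: t-BuLi (2.0 equiv), Et2O, −78 °C; then 5, −78 °C to 0 °C; aq NH4Cl
Reagents that add atoms: tert-butyllithium ([Li]C(C)(C)C)
Why: Bromine–lithium exchange of the vinyl bromide (the organolithium reagent supplies only the lithium of intermediate 6) followed by formylation of the vinyllithium with DMF (Bouveault-type aldehyde synthesis) leaves the allylsilane untouched.

Step 3
Reactants: 7 2-[(trimethylsilyl)methyl]prop-2-enal; 8 tert-butyl(ethenyloxy)dimethylsilane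
Product: 9 (3S)-3-[(tert-butyldimethylsilyl)oxy]-4-methylidene-5-(trimethylsilyl)pentanal
Conditions: confined chiral imidodiphosphorimidate (IDPi) Brønsted acid (1 mol%, enantiomer for Si-face attack), CH2Cl2/pentane, −60 °C
Reagents that add atoms: none
Why: Organocatalytic Mukaiyama aldol reaction in which the chiral silylium–imidodiphosphorimidate ion pair activates the enal, the acetaldehyde enol silane adds to its Si face and the silyl group moves to the aldolate oxygen, so the (S)-carbinol (C1, the first stereocentre) is set by the catalyst and arrives already protected, while the confined pocket prevents a second aldolisation.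

Step 4
Reactants: 9 (3S)-3-[(tert-butyldimethylsilyl)oxy]-4-methylidene-5-(trimethylsilyl)pentanal; 3 (2Z)-3-iodobut-2-en-1-ol
Product: 10 (2Z,4S,6S)-6-[(tert-butyldimethylsilyl)oxy]-3-methyl-7-methylidene-8-(trimethylsilyl)oct-2-ene-1,4-diol
Conditions: CrCl2 (3 equiv), NiCl2 (2 mol%), (R)-4-isopropyl-oxazolinylaryl methanesulfonamide ligand (3.3 equiv), Et3N, THF, rt
Reagents that add atoms: none
Why: Asymmetric Nozaki–Hiyama–Kishi coupling in which the nickel-derived (Z)-alkenylchromium species (geometry retained, free hydroxyl tolerated) adds to the Re face of the aldehyde under control of the chromium-bound chiral sulfonamide ligand, giving the (S)-carbinol at C3 anti to the C1 silyloxy group, the sense also weakly favoured by the β-silyloxy aldehyde itself.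

Step 5
Reactants: 10 (2Z,4S,6S)-6-[(tert-butyldimethylsilyl)oxy]-3-methyl-7-methylidene-8-(trimethylsilyl)oct-2-ene-1,4-diol
Product: 11 (2Z,4S,6S)-1,4,6-tris[(tert-butyldimethylsilyl)oxy]-3-methyl-7-methylidene-8-(trimethylsilyl)oct-2-ene
Conditions: TBSOTf (2.4 equiv), 2,6-lutidine, CH2Cl2, −78 °C to 0 °C
Reagents that add atoms: tert-butyldimethylsilyl triflate (CC(C)(C)[Si](C)(C)OS(=O)(=O)C(F)(F)F)
Why: Standard silylation of both hydroxyl groups under buffered conditions that do not protodesilylate the allylsilane; no stereocentre is touched.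

Step 6
Reactants: 12 2,2-dimethoxyacetaldehyde; 13 methyl prop-2-enoate
Product: 14 methyl 3-hydroxy-4,4-dimethoxy-2-methylidenebutanoate (racemic)
Conditions: DABCO (0.5 equiv), dioxane/H2O, rt
Reagents that add atoms: none
Why: Morita–Baylis–Hillman reaction of the activated α-alkoxy aldehyde with the DABCO-derived ammonium enolate of the acrylate; the racemic carbinol is erased in the next step.

Step 7
Reactants: 14 methyl 3-hydroxy-4,4-dimethoxy-2-methylidenebutanoate (racemic)
Product: 15 methyl (2Z)-2-(bromomethyl)-4-oxobut-2-enoate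
Conditions: 48% aq HBr, H2SO4 (cat.), CH2Cl2, 0 °C to rt
Reagents that add atoms: hydrogen bromide (Br)
Why: Acid-mediated SN2′ bromination with allylic transposition gives the thermodynamically preferred (Z)-2-(bromomethyl)enoate (formyl group trans to the ester) and the aqueous acid hydrolyses the dimethyl acetal in the same operation.

Step 8
Reactants: 11 (2Z,4S,6S)-1,4,6-tris[(tert-butyldimethylsilyl)oxy]-3-methyl-7-methylidene-8-(trimethylsilyl)oct-2-ene; 15 methyl (2Z)-2-(bromomethyl)-4-oxobut-2-enoate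
Product: 16 methyl (2Z,4R,7S,9S,10Z)-2-(bromomethyl)-7,9,12-tris[(tert-butyldimethylsilyl)oxy]-10-methyl-6-methylidene-4-[(trimethylsilyl)oxy]dodeca-2,10-dienoate
Conditions: confined chiral IDPi Brønsted acid (2 mol%, enantiomer for Re-face attack), toluene, −78 °C to −40 °C
Reagents that add atoms: none
Why: Catalytic asymmetric Hosomi–Sakurai allylation in which the chiral silylium ion pair activates the electron-poor enal, the 2-substituted allylsilane adds 1,2 to its Re face through an open transition state to give the (R)-carbinol at C8 under catalyst control, and the trimethylsilyl group ends on the new oxygen; the amine-free conditions leave the allylic bromide intact.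

Step 9
Reactants: 16 methyl (2Z,4R,7S,9S,10Z)-2-(bromomethyl)-7,9,12-tris[(tert-butyldimethylsilyl)oxy]-10-methyl-6-methylidene-4-[(trimethylsilyl)oxy]dodeca-2,10-dienoate
Product: 18 methyl (2E,4R,7S,9S,10Z)-7,9,12-tris[(tert-butyldimethylsilyl)oxy]-4-hydroxy-10-methyl-6-methylidene-2-[(4,4,5,5-tetramethyl-1,3,2-dioxaborolan-2-yl)methyl]dodeca-2,10-dienoate, via boronate silyl ether 17 (not isolated)
Conditions: B2pin2 (1.2 equiv), Pd2(dba)3 (2.5 mol%), THF, 40 °C; then citric acid, MeOH, 0 °C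
Reagents that add atoms: bis(pinacolato)diboron (CC1(C)OB(OC1(C)C)B1OC(C)(C)C(C)(C)O1)
Why: Miyaura-type allylic borylation: zerovalent palladium forms a π-allyl complex from the bromide, transmetalation with the diboron and reductive elimination at the primary terminus give the conjugated allylboronate with unchanged alkene geometry (C8 cis to CH2B), and mild acidic methanol then removes only the trimethylsilyl ether; borylating before deprotection avoids cyclisation of a γ-hydroxy allylic bromide.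

Step 10
Reactants: 18 methyl (2E,4R,7S,9S,10Z)-7,9,12-tris[(tert-butyldimethylsilyl)oxy]-4-hydroxy-10-methyl-6-methylidene-2-[(4,4,5,5-tetramethyl-1,3,2-dioxaborolan-2-yl)methyl]dodeca-2,10-dienoate; 19 (2Z)-2-methylbut-2-enoic acid (angelic acid)
Product: 21 methyl (2E,4R,7S,9S,10Z)-7,9,12-tris[(tert-butyldimethylsilyl)oxy]-10-methyl-6-methylidene-4-{[(2Z)-2-methylbut-2-enoyl]oxy}-2-[(4,4,5,5-tetramethyl-1,3,2-dioxaborolan-2-yl)methyl]dodeca-2,10-dienoate, via mixed anhydride 20 (not isolated)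
Conditions: 19, 2,4,6-Cl3C6H2COCl, Et3N, toluene, rt; then 18, toluene, 75 °C
Reagents that add atoms: 2,4,6-trichlorobenzoyl chloride (O=C(Cl)c1c(Cl)cc(Cl)cc1Cl)
Why: Yamaguchi esterification through the mixed trichlorobenzoic anhydride (the aroyl group of the acid chloride is found in intermediate 20 only) acylates the hindered allylic alcohol with retention at C8, and omitting a nucleophilic pyridine catalyst keeps the (Z)-angelate from isomerising to the tiglate; the allylboronate tolerates the amine base.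

Step 11
Reactants: 21 methyl (2E,4R,7S,9S,10Z)-7,9,12-tris[(tert-butyldimethylsilyl)oxy]-10-methyl-6-methylidene-4-{[(2Z)-2-methylbut-2-enoyl]oxy}-2-[(4,4,5,5-tetramethyl-1,3,2-dioxaborolan-2-yl)methyl]dodeca-2,10-dienoate
Product: 22 methyl (2E,4R,7S,9S,10Z)-7,9-bis[(tert-butyldimethylsilyl)oxy]-12-hydroxy-10-methyl-6-methylidene-4-{[(2Z)-2-methylbut-2-enoyl]oxy}-2-[(4,4,5,5-tetramethyl-1,3,2-dioxaborolan-2-yl)methyl]dodeca-2,10-dienoate
Conditions: PPTS (0.2 equiv), MeOH/CH2Cl2, 0 °C to rt
Reagents that add atoms: none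
Why: Selective acid-catalysed methanolysis, since the primary allylic silyl ether is cleaved far faster than the two secondary ones and the pinacol boronate and angelate are stable to mild acid.

Step 12
Reactants: 22 methyl (2E,4R,7S,9S,10Z)-7,9-bis[(tert-butyldimethylsilyl)oxy]-12-hydroxy-10-methyl-6-methylidene-4-{[(2Z)-2-methylbut-2-enoyl]oxy}-2-[(4,4,5,5-tetramethyl-1,3,2-dioxaborolan-2-yl)methyl]dodeca-2,10-dienoate
Product: 25 (1S,3S,6S,7R,8R,4Z)-8-angeloyloxy-1,3-bis[(tert-butyldimethylsilyl)oxy]germacra-4,10(14),11(13)-trien-12,6-olide, via seco-enal 23 (not isolated), via borate ester 24 (not isolated)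
Conditions: MnO2, CH2Cl2, rt; filter; then (R)-TRIP [(R)-3,3′-bis(2,4,6-triisopropylphenyl)-1,1′-binaphthyl-2,2′-diyl hydrogen phosphate] (10 mol%), 4 Å MS, toluene (2 mM), 0 °C to 40 °C
Reagents that add atoms: none
Why: Proposed new method: after neutral MnO2 oxidation to the (Z)-enal, the chiral phosphoric acid hydrogen-bonds to a boronate oxygen and the formyl C–H, so the otherwise sluggish 2-alkoxycarbonyl allylboronate adds intramolecularly to the Re face of the aldehyde through a closed chair Zimmerman–Traxler transition state in which the C8 substituent cis to CH2B is axial, giving the 6,7-syn adduct (6S,7S) with the new bond formed anti to the C9 chain of the (8R) centre whose hydrogen lies in the alkene plane to avoid allylic 1,3-strain (substrate bias and catalyst matched), and the resulting borate lactonises onto the methyl ester to the cis-fused α-methylene γ-lactone; the closest known reactions are the intermolecular phosphoric-acid-catalysed allylboration of aldehydes with 2-alkoxycarbonyl allylboronates and the chromium-mediated intramolecular allylation used to close germacranolides, and what is new is its use as a metal-free ten-membered ring closure that avoids an allylmetal able to eliminate the C8 acyloxy group.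

Step 13
Reactants: 25 (1S,3S,6S,7R,8R,4Z)-8-angeloyloxy-1,3-bis[(tert-butyldimethylsilyl)oxy]germacra-4,10(14),11(13)-trien-12,6-olide
Product: 26 (1S,3S,6S,7R,8R,4Z)-8-angeloyloxy-1,3-dihydroxygermacra-4,10(14),11(13)-trien-12,6-olide (CNP0175889.6)
Conditions: HF·pyridine, pyridine, THF, 0 °C to rt
Reagents that add atoms: none
Why: Buffered fluoride desilylation cleaves both secondary silyl ethers without base, so the α-methylene lactone and the angelate are not exposed to alkoxide (no oxa-Michael addition or acyl migration) and no stereocentre is affected.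

**Compound list**

1 | but-2-yn-1-ol | CC#CCO | starting material
2 | sodium 2,2-bis(2-methoxyethoxy)-3-methyl-2,5-dihydro-1,2-oxaaluminol-2-uide (cyclic Z-alkenylalanate) | [Na+].COCCO[Al-]1(OCCOC)OCC=C1C | intermediate
3 | (2Z)-3-iodobut-2-en-1-ol | C/C([I])=C/CO | intermediate
4 | (2-bromoprop-2-en-1-yl)trimethylsilane | C=C(Br)C[Si](C)(C)C | starting material
5 | N,N-dimethylformamide | CN(C)C=O | starting material
6 | [3-(trimethylsilyl)prop-1-en-2-yl]lithium | [Li]C(=C)C[Si](C)(C)C | intermediate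
7 | 2-[(trimethylsilyl)methyl]prop-2-enal | C=C(C[Si](C)(C)C)C=O | intermediate
8 | tert-butyl(ethenyloxy)dimethylsilane | C=CO[Si](C)(C)C(C)(C)C | starting material
9 | (3S)-3-[(tert-butyldimethylsilyl)oxy]-4-methylidene-5-(trimethylsilyl)pentanal | O=CC[C@H](O[Si](C)(C)C(C)(C)C)C(=C)C[Si](C)(C)C | intermediate
10 | (2Z,4S,6S)-6-[(tert-butyldimethylsilyl)oxy]-3-methyl-7-methylidene-8-(trimethylsilyl)oct-2-ene-1,4-diol | OC/C=C(/C)[C@@H](O)C[C@H](O[Si](C)(C)C(C)(C)C)C(=C)C[Si](C)(C)C | intermediate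
11 | (2Z,4S,6S)-1,4,6-tris[(tert-butyldimethylsilyl)oxy]-3-methyl-7-methylidene-8-(trimethylsilyl)oct-2-ene | CC(C)(C)[Si](C)(C)OC/C=C(/C)[C@@H](O[Si](C)(C)C(C)(C)C)C[C@H](O[Si](C)(C)C(C)(C)C)C(=C)C[Si](C)(C)C | intermediate
12 | 2,2-dimethoxyacetaldehyde | COC(OC)C=O | starting material
13 | methyl prop-2-enoate (methyl acrylate) | C=CC(=O)OC | starting material
14 | methyl 3-hydroxy-4,4-dimethoxy-2-methylidenebutanoate (racemic) | C=C(C(=O)OC)C(O)C(OC)OC | intermediate
15 | methyl (2Z)-2-(bromomethyl)-4-oxobut-2-enoate | O=C/C=C(\CBr)C(=O)OC | intermediate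
16 | methyl (2Z,4R,7S,9S,10Z)-2-(bromomethyl)-7,9,12-tris[(tert-butyldimethylsilyl)oxy]-10-methyl-6-methylidene-4-[(trimethylsilyl)oxy]dodeca-2,10-dienoate | CC(C)(C)[Si](C)(C)OC/C=C(/C)[C@@H](O[Si](C)(C)C(C)(C)C)C[C@H](O[Si](C)(C)C(C)(C)C)C(=C)C[C@@H](O[Si](C)(C)C)/C=C(\CBr)C(=O)OC | intermediate
17 | methyl (2E,4R,7S,9S,10Z)-7,9,12-tris[(tert-butyldimethylsilyl)oxy]-10-methyl-6-methylidene-2-[(4,4,5,5-tetramethyl-1,3,2-dioxaborolan-2-yl)methyl]-4-[(trimethylsilyl)oxy]dodeca-2,10-dienoate | CC(C)(C)[Si](C)(C)OC/C=C(/C)[C@@H](O[Si](C)(C)C(C)(C)C)C[C@H](O[Si](C)(C)C(C)(C)C)C(=C)C[C@@H](O[Si](C)(C)C)/C=C(\CB1OC(C)(C)C(C)(C)O1)C(=O)OC | intermediate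
18 | methyl (2E,4R,7S,9S,10Z)-7,9,12-tris[(tert-butyldimethylsilyl)oxy]-4-hydroxy-10-methyl-6-methylidene-2-[(4,4,5,5-tetramethyl-1,3,2-dioxaborolan-2-yl)methyl]dodeca-2,10-dienoate | CC(C)(C)[Si](C)(C)OC/C=C(/C)[C@@H](O[Si](C)(C)C(C)(C)C)C[C@H](O[Si](C)(C)C(C)(C)C)C(=C)C[C@@H](O)/C=C(\CB1OC(C)(C)C(C)(C)O1)C(=O)OC | intermediate
19 | (2Z)-2-methylbut-2-enoic acid (angelic acid) | C/C=C(/C)C(=O)O | starting material
20 | (2Z)-2-methylbut-2-enoic 2,4,6-trichlorobenzoic anhydride | C/C=C(/C)C(=O)OC(=O)c1c(Cl)cc(Cl)cc1Cl | intermediate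
21 | methyl (2E,4R,7S,9S,10Z)-7,9,12-tris[(tert-butyldimethylsilyl)oxy]-10-methyl-6-methylidene-4-{[(2Z)-2-methylbut-2-enoyl]oxy}-2-[(4,4,5,5-tetramethyl-1,3,2-dioxaborolan-2-yl)methyl]dodeca-2,10-dienoate | CC(C)(C)[Si](C)(C)OC/C=C(/C)[C@@H](O[Si](C)(C)C(C)(C)C)C[C@H](O[Si](C)(C)C(C)(C)C)C(=C)C[C@@H](OC(=O)/C(C)=C\C)/C=C(\CB1OC(C)(C)C(C)(C)O1)C(=O)OC | intermediate
22 | methyl (2E,4R,7S,9S,10Z)-7,9-bis[(tert-butyldimethylsilyl)oxy]-12-hydroxy-10-methyl-6-methylidene-4-{[(2Z)-2-methylbut-2-enoyl]oxy}-2-[(4,4,5,5-tetramethyl-1,3,2-dioxaborolan-2-yl)methyl]dodeca-2,10-dienoate | OC/C=C(/C)[C@@H](O[Si](C)(C)C(C)(C)C)C[C@H](O[Si](C)(C)C(C)(C)C)C(=C)C[C@@H](OC(=O)/C(C)=C\C)/C=C(\CB1OC(C)(C)C(C)(C)O1)C(=O)OC | intermediate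
23 | methyl (2E,4R,7S,9S,10Z)-7,9-bis[(tert-butyldimethylsilyl)oxy]-10-methyl-6-methylidene-4-{[(2Z)-2-methylbut-2-enoyl]oxy}-12-oxo-2-[(4,4,5,5-tetramethyl-1,3,2-dioxaborolan-2-yl)methyl]dodeca-2,10-dienoate (seco-enal) | O=C/C=C(/C)[C@@H](O[Si](C)(C)C(C)(C)C)C[C@H](O[Si](C)(C)C(C)(C)C)C(=C)C[C@@H](OC(=O)/C(C)=C\C)/C=C(\CB1OC(C)(C)C(C)(C)O1)C(=O)OC | intermediate
24 | methyl (1S,3S,6S,7S,8R,4Z)-8-angeloyloxy-1,3-bis[(tert-butyldimethylsilyl)oxy]-6-[(4,4,5,5-tetramethyl-1,3,2-dioxaborolan-2-yl)oxy]germacra-4,10(14),11(13)-trien-12-oate (borate ester; same spatial arrangement as 25; the C7 descriptor differs by CIP ranking only) | C=C(C(=O)OC)[C@H]1[C@@H](OB2OC(C)(C)C(C)(C)O2)/C=C(/C)[C@@H](O[Si](C)(C)C(C)(C)C)C[C@H](O[Si](C)(C)C(C)(C)C)C(=C)C[C@H]1OC(=O)/C(C)=C\C | intermediate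
25 | (1S,3S,6S,7R,8R,4Z)-8-angeloyloxy-1,3-bis[(tert-butyldimethylsilyl)oxy]germacra-4,10(14),11(13)-trien-12,6-olide | C=C1C(=O)O[C@H]2/C=C(/C)[C@@H](O[Si](C)(C)C(C)(C)C)C[C@H](O[Si](C)(C)C(C)(C)C)C(=C)C[C@@H](OC(=O)/C(C)=C\C)[C@@H]12 | intermediate
26 | (1S,3S,6S,7R,8R,4Z)-8-angeloyloxy-1,3-dihydroxygermacra-4,10(14),11(13)-trien-12,6-olide (CNP0175889.6) | C=C1C(=O)O[C@H]2/C=C(/C)[C@@H](O)C[C@H](O)C(=C)C[C@@H](OC(=O)/C(C)=C\C)[C@@H]12 | target

**Step count and risks**

Total step count: 13. Longest linear sequence: 10 steps (steps 2, 3, 4, 5, 8, 9, 10, 11, 12, 13). Two steps are telescoped (9 and 12), and the only pure protecting-group operations are steps 5, 11 and 13.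

The three steps most likely to fail:

Step 12 (the proposed new ring closure). It may give oligomers, an unreactive boronate or the wrong C6/C7 diastereomer. The fallback uses the known chromium-mediated intramolecular Nozaki–Hiyama–Kishi allylation with in situ lactonisation, the established way to close germacranolides. It sets out from 16 and keeps the allylic bromide: direct acylation of the trimethylsilyl ether with angelic anhydride and catalytic Sc(OTf)3 in MeCN at −20 °C gives the bromo angelate F1; PPTS in MeOH removes the primary silyl group to give the allylic alcohol F2; MnO2 gives the bromo enal F3; slow addition of F3 to CrCl2 in THF/DMF at high dilution forms the C6–C7 bond and the lactone, and the route is rejoined at 25.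

Step 8 (catalyst-controlled Hosomi–Sakurai union of two elaborate partners). The C8 selectivity or the conversion may be poor. The fallback separates bond formation from stereocontrol. It sets out from 11 (with 15): BF3·OEt2-promoted Hosomi–Sakurai addition in CH2Cl2 at −78 °C gives the C8-epimeric alcohols F4; Dess–Martin periodinane buffered with NaHCO3 gives the ketone F5; Corey–Bakshi–Shibata reduction ((S)-Me-CBS oxazaborolidine, catecholborane, −78 °C, enone alkenyl group as the large substituent) gives the (8R)-alcohol F6; neutral silylation with N,O-bis(trimethylsilyl)acetamide rejoins the route at 16.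

Step 4 (ligand-controlled addition at C3). The diastereoselectivity next to the β-silyloxy group may be low. The fallback replaces the stereoselective C–C bond formation by a ketone reduction. It sets out from 3 (with 9): TBSCl and imidazole give the silylated iodide F7; iodine–lithium exchange (t-BuLi, Et2O, −78 °C) and addition to 9 give the C3-epimeric alcohols F8; Dess–Martin oxidation gives the (Z)-enone F9; Corey–Bakshi–Shibata reduction ((R)-Me-CBS oxazaborolidine, catecholborane) gives the (3S)-alcohol F10; TBSOTf and 2,6-lutidine rejoin the route at 11.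

**Further compounds**

F1 | step 12 | methyl (2Z,4R,7S,9S,10Z)-2-(bromomethyl)-7,9,12-tris[(tert-butyldimethylsilyl)oxy]-10-methyl-6-methylidene-4-{[(2Z)-2-methylbut-2-enoyl]oxy}dodeca-2,10-dienoate | CC(C)(C)[Si](C)(C)OC/C=C(/C)[C@@H](O[Si](C)(C)C(C)(C)C)C[C@H](O[Si](C)(C)C(C)(C)C)C(=C)C[C@@H](OC(=O)/C(C)=C\C)/C=C(\CBr)C(=O)OC
F2 | step 12 | methyl (2Z,4R,7S,9S,10Z)-2-(bromomethyl)-7,9-bis[(tert-butyldimethylsilyl)oxy]-12-hydroxy-10-methyl-6-methylidene-4-{[(2Z)-2-methylbut-2-enoyl]oxy}dodeca-2,10-dienoate | OC/C=C(/C)[C@@H](O[Si](C)(C)C(C)(C)C)C[C@H](O[Si](C)(C)C(C)(C)C)C(=C)C[C@@H](OC(=O)/C(C)=C\C)/C=C(\CBr)C(=O)OC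
F3 | step 12 | methyl (2Z,4R,7S,9S,10Z)-2-(bromomethyl)-7,9-bis[(tert-butyldimethylsilyl)oxy]-10-methyl-6-methylidene-4-{[(2Z)-2-methylbut-2-enoyl]oxy}-12-oxododeca-2,10-dienoate | O=C/C=C(/C)[C@@H](O[Si](C)(C)C(C)(C)C)C[C@H](O[Si](C)(C)C(C)(C)C)C(=C)C[C@@H](OC(=O)/C(C)=C\C)/C=C(\CBr)C(=O)OC
F4 | step 8 | methyl (2Z,7S,9S,10Z)-2-(bromomethyl)-7,9,12-tris[(tert-butyldimethylsilyl)oxy]-4-hydroxy-10-methyl-6-methylidenedodeca-2,10-dienoate (C4 epimers) | CC(C)(C)[Si](C)(C)OC/C=C(/C)[C@@H](O[Si](C)(C)C(C)(C)C)C[C@H](O[Si](C)(C)C(C)(C)C)C(=C)CC(O)/C=C(\CBr)C(=O)OC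
F5 | step 8 | methyl (2Z,7S,9S,10Z)-2-(bromomethyl)-7,9,12-tris[(tert-butyldimethylsilyl)oxy]-10-methyl-6-methylidene-4-oxododeca-2,10-dienoate | CC(C)(C)[Si](C)(C)OC/C=C(/C)[C@@H](O[Si](C)(C)C(C)(C)C)C[C@H](O[Si](C)(C)C(C)(C)C)C(=C)CC(=O)/C=C(\CBr)C(=O)OC
F6 | step 8 | methyl (2Z,4R,7S,9S,10Z)-2-(bromomethyl)-7,9,12-tris[(tert-butyldimethylsilyl)oxy]-4-hydroxy-10-methyl-6-methylidenedodeca-2,10-dienoate | CC(C)(C)[Si](C)(C)OC/C=C(/C)[C@@H](O[Si](C)(C)C(C)(C)C)C[C@H](O[Si](C)(C)C(C)(C)C)C(=C)C[C@@H](O)/C=C(\CBr)C(=O)OC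
F7 | step 4 | tert-butyl{[(2Z)-3-iodobut-2-en-1-yl]oxy}dimethylsilane | C/C([I])=C/CO[Si](C)(C)C(C)(C)C
F8 | step 4 | (2Z,6S)-1,6-bis[(tert-butyldimethylsilyl)oxy]-3-methyl-7-methylidene-8-(trimethylsilyl)oct-2-en-4-ol (C4 epimers) | CC(C)(C)[Si](C)(C)OC/C=C(/C)C(O)C[C@H](O[Si](C)(C)C(C)(C)C)C(=C)C[Si](C)(C)C
F9 | step 4 | (2Z,6S)-1,6-bis[(tert-butyldimethylsilyl)oxy]-3-methyl-7-methylidene-8-(trimethylsilyl)oct-2-en-4-one | CC(C)(C)[Si](C)(C)OC/C=C(/C)C(=O)C[C@H](O[Si](C)(C)C(C)(C)C)C(=C)C[Si](C)(C)C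
F10 | step 4 | (2Z,4S,6S)-1,6-bis[(tert-butyldimethylsilyl)oxy]-3-methyl-7-methylidene-8-(trimethylsilyl)oct-2-en-4-ol | CC(C)(C)[Si](C)(C)OC/C=C(/C)[C@@H](O)C[C@H](O[Si](C)(C)C(C)(C)C)C(=C)C[Si](C)(C)C
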